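Positions follow germacrane numbering (ring C1–C10; lactone C6–O–C12(=O)–C11=C7; C13 is the acetoxymethyl carbon). Everything rests on disconnecting the lactone O–C6 bond: the butenolide ring contains a 1,4-dioxygenated but-2-ene, O–C6–C7=C11–C13–OAc, so a palladium-catalysed 1,4-acetoxylactonisation of a conjugated diene acid closes the furanone at C6, moves the double bond into the ring (C7=C11) and puts the acetate on C13 in one operation. The precursor is a ten-membered 1(10),4,6-triene (E at C1=C10, ring-cis elsewhere) with the C3 acetate in place and a CH2=C(CO2H) group on C7, made by Nozaki–Hiyama–Kishi macrocyclisation. A last singlet-oxygen ene reaction installs the C1 hydroperoxide and the C10 methylene.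

Key step: step 21

Remark: compounds 1, 2, 8, 22 and 23 are taken as commercial; the C6 configuration in step 21 and the C1 configuration in step 22 rest on a conformational argument and not on a calculation.

Step 1
Reactants: 1 3-[(tert-butyldimethylsilyl)oxy]propanal; 2 isopropenylmagnesium bromide, CH2=C(CH3)MgBr
Product: 3 rac-5-[(tert-butyldimethylsilyl)oxy]-2-methylpent-1-en-3-ol
Conditions: THF, −78 to 0 °C; then H2O
Reagents that add atoms: none
Why: Grignard 1,2-addition to the aldehyde gives the secondary allylic alcohol, whose stereocentre is destroyed in step 2, so the racemate is used.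

Step 2
Reactants: 3 rac-5-[(tert-butyldimethylsilyl)oxy]-2-methylpent-1-en-3-ol
Product: 5 ethyl (4E)-7-[(tert-butyldimethylsilyl)oxy]-4-methylhept-4-enoate, via mixed ketene acetal 4 (not isolated)
Conditions: MeC(OEt)3 (excess), EtCO2H (cat.), 140 °C, EtOH distilled off
Reagents that add atoms: triethyl orthoacetate, CC(OCC)(OCC)OCC
Why: Johnson–Claisen rearrangement through a chair transition state with the CH2CH2OSi group equatorial should set the E-trisubstituted C1=C10 olefin and add C8 and C7.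

Step 3
Reactants: 5 ethyl (4E)-7-[(tert-butyldimethylsilyl)oxy]-4-methylhept-4-enoate
Product: 6 (4E)-7-[(tert-butyldimethylsilyl)oxy]-4-methylhept-4-enal
Conditions: iBu2AlH (1.1 equiv), CH2Cl2, −78 °C; then H2O
Reagents that add atoms: none
Why: Partial ester reduction stops at the aluminium hemiacetal at low temperature, which gives the aldehyde on work-up.

Step 4
Reactants: 6 (4E)-7-[(tert-butyldimethylsilyl)oxy]-4-methylhept-4-enal
Product: 7 tert-butyl{[(3E)-6-(1,3-dithian-2-yl)-4-methylhex-3-en-1-yl]oxy}dimethylsilane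
Conditions: HS(CH2)3SH, BF3·OEt2 (cat.), CH2Cl2, −40 °C
Reagents that add atoms: propane-1,3-dithiol, SCCCS
Why: Lewis-acid-catalysed dithioacetalisation turns the C7 aldehyde into a 1,3-dithiane, the acyl-anion equivalent (polarity reversal) for the next C–C bond.

Step 5
Reactants: 8 ethyl but-2-ynoate
Product: 9 ethyl (2Z)-3-iodobut-2-enoate
Conditions: NaI, AcOH, 115 °C
Reagents that add atoms: sodium iodide, [Na+].[I-]
Why: Conjugate anti-hydroiodination of the ynoate (iodide to C3, protonation anti) should give the Z-iodoalkenoate.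

Step 6
Reactants: 9 ethyl (2Z)-3-iodobut-2-enoate
Product: 10 (2Z)-3-iodobut-2-en-1-ol
Conditions: iBu2AlH (2.2 equiv), CH2Cl2, −78 to 0 °C; then H2O
Reagents that add atoms: none
Why: 1,2-Reduction of the ester by two hydride transfers gives the allylic alcohol without touching the vinyl iodide.

Step 7
Reactants: 10 (2Z)-3-iodobut-2-en-1-ol
Product: 11 (2Z)-1-bromo-3-iodobut-2-ene
Conditions: CBr4, PPh3, CH2Cl2, 0 °C
Reagents that add atoms: tetrabromomethane, BrC(Br)(Br)Br
Why: Appel bromination converts the primary allylic alcohol into the bromide with retention of the olefin geometry.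

Step 8
Reactants: 7 tert-butyl{[(3E)-6-(1,3-dithian-2-yl)-4-methylhex-3-en-1-yl]oxy}dimethylsilane; 11 (2Z)-1-bromo-3-iodobut-2-ene
Product: 13 tert-butyl{[(3E)-6-{2-[(2Z)-3-iodobut-2-en-1-yl]-1,3-dithian-2-yl}-4-methylhex-3-en-1-yl]oxy}dimethylsilane, via 2-lithio-1,3-dithiane 12 (not isolated)
Conditions: n-BuLi, THF, −30 °C; then 11, −78 °C
Reagents that add atoms: none
Why: Corey–Seebach alkylation: the lithiated dithiane displaces the primary allylic bromide by SN2, faster than iodine–lithium exchange at the vinyl iodide, and forms the C6–C7 bond.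

Step 9
Reactants: 13 tert-butyl{[(3E)-6-{2-[(2Z)-3-iodobut-2-en-1-yl]-1,3-dithian-2-yl}-4-methylhex-3-en-1-yl]oxy}dimethylsilane
Product: 14 (3E)-6-{2-[(2Z)-3-iodobut-2-en-1-yl]-1,3-dithian-2-yl}-4-methylhex-3-en-1-ol
Conditions: Bu4NF, THF, 0 °C
Reagents that add atoms: none
Why: Fluoride-mediated desilylation frees the primary alcohol and leaves dithiane, vinyl iodide and olefins untouched.

Step 10
Reactants: 14 (3E)-6-{2-[(2Z)-3-iodobut-2-en-1-yl]-1,3-dithian-2-yl}-4-methylhex-3-en-1-ol
Product: 15 (3E)-6-{2-[(2Z)-3-iodobut-2-en-1-yl]-1,3-dithian-2-yl}-4-methylhex-3-enal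
Conditions: Dess–Martin periodinane, NaHCO3, CH2Cl2, 0 °C
Reagents that add atoms: none
Why: Buffered Dess–Martin oxidation should give the β,γ-unsaturated aldehyde without migration of the C1=C10 bond.

Step 11
Reactants: 15 (3E)-6-{2-[(2Z)-3-iodobut-2-en-1-yl]-1,3-dithian-2-yl}-4-methylhex-3-enal
Product: 16 rac-(8Z,12E)-9,13-dimethyl-1,5-dithiaspiro[5.9]pentadeca-8,12-dien-10-ol
Conditions: CrCl2 (excess), NiCl2 (cat.), DMSO, rt, high dilution; then H2O
Reagents that add atoms: none
Why: Nozaki–Hiyama–Kishi macrocyclisation: the alkenylchromium species from the vinyl iodide adds to the aldehyde, closing the ten-membered ring at C3–C4 with retention of the Z-geometry, helped by the gem-disubstituted dithiane carbon; the racemic carbinol is erased in step 12.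

Step 12
Reactants: 16 rac-(8Z,12E)-9,13-dimethyl-1,5-dithiaspiro[5.9]pentadeca-8,12-dien-10-ol
Product: 17 (8Z,12E)-9,13-dimethyl-1,5-dithiaspiro[5.9]pentadeca-8,12-dien-10-one
Conditions: MnO2, CH2Cl2, rt
Reagents that add atoms: none
Why: Selective MnO2 oxidation of the allylic alcohol gives the macrocyclic enone.

Step 13
Reactants: 17 (8Z,12E)-9,13-dimethyl-1,5-dithiaspiro[5.9]pentadeca-8,12-dien-10-one
Product: 18 (8Z,10S,12E)-9,13-dimethyl-1,5-dithiaspiro[5.9]pentadeca-8,12-dien-10-ol
Conditions: (R)-2-methyl-CBS-oxazaborolidine (cat.), BH3·SMe2, THF, −30 °C; then MeOH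
Reagents that add atoms: none
Why: Corey–Bakshi–Shibata reduction delivers hydride to one carbonyl face (alkenyl group as the large substituent) and should set C3 as S under reagent control.

Step 14
Reactants: 18 (8Z,10S,12E)-9,13-dimethyl-1,5-dithiaspiro[5.9]pentadeca-8,12-dien-10-ol
Product: 19 (8Z,10S,12E)-9,13-dimethyl-1,5-dithiaspiro[5.9]pentadeca-8,12-dien-10-yl acetate
Conditions: Ac2O, pyridine, DMAP (cat.), CH2Cl2, 0 °C
Reagents that add atoms: acetic anhydride, CC(=O)OC(C)=O
Why: DMAP-catalysed acylation of the secondary allylic alcohol proceeds with retention at C3.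

Step 15
Reactants: 19 (8Z,10S,12E)-9,13-dimethyl-1,5-dithiaspiro[5.9]pentadeca-8,12-dien-10-yl acetate
Product: 20 (1S,2Z,8E)-2,8-dimethyl-5-oxocyclodeca-2,8-dien-1-yl acetate
Conditions: MeI, CaCO3, MeCN–H2O, 45 °C
Reagents that add atoms: water, O
Why: Alkylative dethioacetalisation (S-methylation, then hydrolysis) unmasks the C7 ketone under near-neutral conditions that spare the allylic acetate.

Step 16
Reactants: 20 (1S,2Z,8E)-2,8-dimethyl-5-oxocyclodeca-2,8-dien-1-yl acetate
Product: 21 (1S,2Z,4E,8E)-2,8-dimethyl-5-{[(trifluoromethyl)sulfonyl]oxy}cyclodeca-2,4,8-trien-1-yl acetate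
Conditions: Tf2O, 2,6-di-tert-butyl-4-methylpyridine, CH2Cl2, −78 to 0 °C
Reagents that add atoms: trifluoromethanesulfonic anhydride, O=S(=O)(OS(=O)(=O)C(F)(F)F)C(F)(F)F
Why: Enol triflate formation with a hindered pyridine: the O-triflyl oxocarbenium ion loses the more acidic allylic C6 proton to give the conjugated ring-cis dienyl triflate, without a free dienolate that could expel the C3 acetate.

Step 17
Reactants: 22 prop-2-ynoic acid; 23 2-(trimethylsilyl)ethanol
Product: 24 2-(trimethylsilyl)ethyl prop-2-ynoate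
Conditions: DCC, DMAP (cat.), CH2Cl2, 0 °C
Reagents that add atoms: none
Why: Steglich (carbodiimide) esterification of the alkynoic acid.

Step 18
Reactants: 24 2-(trimethylsilyl)ethyl prop-2-ynoate
Product: 25 2-(trimethylsilyl)ethyl 2-(tributylstannyl)prop-2-enoate
Conditions: Bu3SnH, Pd(PPh3)4 (cat.), THF, 0 °C
Reagents that add atoms: tributyltin hydride, CCCC[SnH](CCCC)CCCC
Why: Palladium-catalysed syn-hydrostannation of the propiolate places tin mainly on the α-carbon.

Step 19
Reactants: 21 (1S,2Z,4E,8E)-2,8-dimethyl-5-{[(trifluoromethyl)sulfonyl]oxy}cyclodeca-2,4,8-trien-1-yl acetate; 25 2-(trimethylsilyl)ethyl 2-(tributylstannyl)prop-2-enoate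
Product: 26 2-(trimethylsilyl)ethyl 2-[(1E,3Z,5S,7E)-5-(acetyloxy)-4,8-dimethylcyclodeca-1,3,7-trien-1-yl]prop-2-enoate
Conditions: Pd2(dba)3 (cat.), AsPh3, CuI (cat.), NMP, rt
Reagents that add atoms: none
Why: Stille cross-coupling forms the C7–C11 bond with retention of the ring-cis C6=C7 geometry; the weakly donating arsine and room temperature should keep zerovalent palladium from ionising the allylic acetate.

Step 20
Reactants: 26 2-(trimethylsilyl)ethyl 2-[(1E,3Z,5S,7E)-5-(acetyloxy)-4,8-dimethylcyclodeca-1,3,7-trien-1-yl]prop-2-enoate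
Product: 27 2-[(1E,3Z,5S,7E)-5-(acetyloxy)-4,8-dimethylcyclodeca-1,3,7-trien-1-yl]prop-2-enoic acid
Conditions: Bu4NF, THF, 0 °C; then cold dilute HCl
Reagents that add atoms: none
Why: Fluoride-induced β-elimination of the 2-(trimethylsilyl)ethyl ester frees the acid without hydroxide that would cleave the acetate.

Step 21
Reactants: 27 2-[(1E,3Z,5S,7E)-5-(acetyloxy)-4,8-dimethylcyclodeca-1,3,7-trien-1-yl]prop-2-enoic acid
Product: 28 (3S,6R)-3,13-bis(acetyloxy)germacra-1(10)E,4Z,7(11)-trien-12,6-olide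
Conditions: Pd(OAc)2 (5 mol %), p-benzoquinone (20 mol %), MnO2, AcOH–acetone (1:4), rt
Reagents that add atoms: acetic acid, CC(=O)O
Why: Proposed new method: divalent palladium coordinates the C6=C7 bond of the 2-carboxy-1,3-diene (C6=C7–C11=C13), the C12 carboxylate adds to C6 anti to the metal, the C7–palladium bond becomes an η3-allyl over C7–C11–C13, and benzoquinone-assisted attack of acetate at the primary C13 terminus releases zerovalent palladium, which the quinone and MnO2 reoxidise. The closest known reaction types are the palladium-catalysed 1,4-acyloxylactonisation of conjugated dienes with a tethered acid and the endo-oxypalladation of alk-3-enoic acids to butenolides; new is that the acid sits on the diene itself. The only ring closed is the butenolide (O–C6 bond), formally by a 5-endo-trig attack that the metal-activated olefin allows, as in 5-endo halolactonisations, and the new C7=C11 bond ends inside this ring. C6 is the only new stereocentre: allylic 1,3-strain across the Z-C4=C5 bond keeps H3 in the olefin plane, so the C3 acetate fixes the twist of the Z,Z-diene, the metal is expected on its outer face and the acid on the inner face, which corresponds to 6R. The step needs this facial selectivity, lactonisation in preference to external acetoxylation of the ring diene, and acetate capture at C13 instead of C7; these rest on the ring conformation, on the five-membered transition state and the deactivation of C4=C5 by the allylic acetate, and on the unhindered terminus that leads to the conjugated lactone. C13 is not stereogenic, so the syn or anti course of the acetate transfer is without consequence.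

Step 22
Reactants: 28 (3S,6R)-3,13-bis(acetyloxy)germacra-1(10)E,4Z,7(11)-trien-12,6-olide
Product: 29 (1R,3S,6R)-3,13-bis(acetyloxy)-1-hydroperoxygermacra-4Z,7(11),10(14)-trien-12,6-olide
Conditions: O2, visible light, tetraphenylporphyrin (cat.), CH2Cl2, −20 °C
Reagents that add atoms: dioxygen, O=O
Why: Schenck ene reaction: singlet oxygen should attack only the electron-rich C1=C10 bond (C4=C5 carries two allylic acyloxy groups, C7=C11 is electron-poor), abstract a C14 methyl hydrogen on the disubstituted side (cis effect) so that oxygen ends on C1 and the olefin moves to C10=C14, and approach the peripheral face of the E-olefin, which is expected to correspond to 1R.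

Compound list
1 | 3-[(tert-butyldimethylsilyl)oxy]propanal | O=CCCO[Si](C)(C)C(C)(C)C | starting material
2 | isopropenylmagnesium bromide, CH2=C(CH3)MgBr | C=C(C)[Mg]Br | starting material
3 | rac-5-[(tert-butyldimethylsilyl)oxy]-2-methylpent-1-en-3-ol | C=C(C)C(O)CCO[Si](C)(C)C(C)(C)C | intermediate
4 | tert-butyl({3-[(1-ethoxyethenyl)oxy]-4-methylpent-4-en-1-yl}oxy)dimethylsilane (mixed ketene acetal, not isolated) | C=C(OCC)OC(CCO[Si](C)(C)C(C)(C)C)C(C)=C | intermediate
5 | ethyl (4E)-7-[(tert-butyldimethylsilyl)oxy]-4-methylhept-4-enoate | CCOC(=O)CC/C(C)=C/CCO[Si](C)(C)C(C)(C)C | intermediate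
6 | (4E)-7-[(tert-butyldimethylsilyl)oxy]-4-methylhept-4-enal | O=CCC/C(C)=C/CCO[Si](C)(C)C(C)(C)C | intermediate
7 | tert-butyl{[(3E)-6-(1,3-dithian-2-yl)-4-methylhex-3-en-1-yl]oxy}dimethylsilane | C1CSC(CC/C(C)=C/CCO[Si](C)(C)C(C)(C)C)SC1 | intermediate
8 | ethyl but-2-ynoate | CC#CC(=O)OCC | starting material
9 | ethyl (2Z)-3-iodobut-2-enoate | C/C(I)=C/C(=O)OCC | intermediate
10 | (2Z)-3-iodobut-2-en-1-ol | C/C(I)=C/CO | intermediate
11 | (2Z)-1-bromo-3-iodobut-2-ene | C/C(I)=C/CBr | intermediate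
12 | 2-lithio derivative of 7 (not isolated) | [Li]C1(CC/C(C)=C/CCO[Si](C)(C)C(C)(C)C)SCCCS1 | intermediate
13 | tert-butyl{[(3E)-6-{2-[(2Z)-3-iodobut-2-en-1-yl]-1,3-dithian-2-yl}-4-methylhex-3-en-1-yl]oxy}dimethylsilane | C/C(I)=C/CC1(CC/C(C)=C/CCO[Si](C)(C)C(C)(C)C)SCCCS1 | intermediate
14 | (3E)-6-{2-[(2Z)-3-iodobut-2-en-1-yl]-1,3-dithian-2-yl}-4-methylhex-3-en-1-ol | C/C(I)=C/CC1(CC/C(C)=C/CCO)SCCCS1 | intermediate
15 | (3E)-6-{2-[(2Z)-3-iodobut-2-en-1-yl]-1,3-dithian-2-yl}-4-methylhex-3-enal | C/C(I)=C/CC1(CC/C(C)=C/CC=O)SCCCS1 | intermediate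
16 | rac-(8Z,12E)-9,13-dimethyl-1,5-dithiaspiro[5.9]pentadeca-8,12-dien-10-ol | C/C1=C\CC(O)/C(C)=C\CC2(CC1)SCCCS2 | intermediate
17 | (8Z,12E)-9,13-dimethyl-1,5-dithiaspiro[5.9]pentadeca-8,12-dien-10-one | C/C1=C\CC(=O)/C(C)=C\CC2(CC1)SCCCS2 | intermediate
18 | (8Z,10S,12E)-9,13-dimethyl-1,5-dithiaspiro[5.9]pentadeca-8,12-dien-10-ol | C/C1=C\C[C@H](O)/C(C)=C\CC2(CC1)SCCCS2 | intermediate
19 | (8Z,10S,12E)-9,13-dimethyl-1,5-dithiaspiro[5.9]pentadeca-8,12-dien-10-yl acetate | C/C1=C\C[C@H](OC(C)=O)/C(C)=C\CC2(CC1)SCCCS2 | intermediate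
20 | (1S,2Z,8E)-2,8-dimethyl-5-oxocyclodeca-2,8-dien-1-yl acetate | C/C1=C\C[C@H](OC(C)=O)/C(C)=C\CC(=O)CC1 | intermediate
21 | (1S,2Z,4E,8E)-2,8-dimethyl-5-{[(trifluoromethyl)sulfonyl]oxy}cyclodeca-2,4,8-trien-1-yl acetate | C/C1=C\C[C@H](OC(C)=O)/C(C)=C\C=C(\OS(=O)(=O)C(F)(F)F)CC1 | intermediate
22 | prop-2-ynoic acid | C#CC(=O)O | starting material
23 | 2-(trimethylsilyl)ethanol | C[Si](C)(C)CCO | starting material
24 | 2-(trimethylsilyl)ethyl prop-2-ynoate | C#CC(=O)OCC[Si](C)(C)C | intermediate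
25 | 2-(trimethylsilyl)ethyl 2-(tributylstannyl)prop-2-enoate | C=C(C(=O)OCC[Si](C)(C)C)[Sn](CCCC)(CCCC)CCCC | intermediate
26 | 2-(trimethylsilyl)ethyl 2-[(1E,3Z,5S,7E)-5-(acetyloxy)-4,8-dimethylcyclodeca-1,3,7-trien-1-yl]prop-2-enoate | C/C1=C\C[C@H](OC(C)=O)/C(C)=C\C=C(\C(=C)C(=O)OCC[Si](C)(C)C)CC1 | intermediate
27 | 2-[(1E,3Z,5S,7E)-5-(acetyloxy)-4,8-dimethylcyclodeca-1,3,7-trien-1-yl]prop-2-enoic acid | C/C1=C\C[C@H](OC(C)=O)/C(C)=C\C=C(\C(=C)C(=O)O)CC1 | intermediate
28 | (3S,6R)-3,13-bis(acetyloxy)germacra-1(10)E,4Z,7(11)-trien-12,6-olide | C/C1=C\C[C@H](OC(C)=O)/C(C)=C\[C@H]2OC(=O)C(COC(C)=O)=C2CC1 | intermediate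
29 | (1R,3S,6R)-3,13-bis(acetyloxy)-1-hydroperoxygermacra-4Z,7(11),10(14)-trien-12,6-olide | C=C1CCC2=C(COC(C)=O)C(=O)O[C@@H]2/C=C(/C)[C@@H](OC(C)=O)C[C@H]1OO | target

Total step count: 22. Longest linear sequence: 17 steps (steps 1–4, 8–16, 19–22).

Steps most likely to fail

Step 21. The diene acid may be diverted by oxypalladation and external acetoxylation of the ring diene, by cycloaddition with the quinone, or by delivery of the carboxylate to the other face of C6=C7 (poor facial selectivity). The fallback uses known reaction types, sets out from acid 27 and returns at 28. Phenylselenolactonisation (PhSeCl, CH2Cl2, −78 °C) should open the seleniranium ion at C6 by the carboxylate in the same 5-endo anti sense and give (3S,6R,7S)-3-(acetyloxy)-7-(phenylselanyl)germacra-1(10)E,4Z,11(13)-trien-12,6-olide F1. Oxidation of this allylic selenide (H2O2, pyridine, CH2Cl2, 0 °C) should trigger the [2,3]-sigmatropic shift of the selenoxide, which moves the double bond to C7=C11 and the oxygen to C13, giving (3S,6R)-3-(acetyloxy)-13-hydroxygermacra-1(10)E,4Z,7(11)-trien-12,6-olide F2. Acetylation (Ac2O, pyridine, DMAP) then gives 28.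

Step 11. Intermolecular coupling (oligomerisation) may outrun ring closure, or the C1=C10 bond may migrate into conjugation with the aldehyde before cyclisation. The fallback sets out from aldehyde 15 and returns at enone 17, so that step 12 is skipped. Pinnick oxidation (NaClO2, NaH2PO4, 2-methylbut-2-ene, t-BuOH–H2O) gives (3E)-6-{2-[(2Z)-3-iodobut-2-en-1-yl]-1,3-dithian-2-yl}-4-methylhex-3-enoic acid F3. Amide formation (MeNHOMe·HCl, EDC·HCl, iPr2NEt) gives the Weinreb amide (3E)-6-{2-[(2Z)-3-iodobut-2-en-1-yl]-1,3-dithian-2-yl}-N-methoxy-N,4-dimethylhex-3-enamide F4. Iodine–lithium exchange (t-BuLi, 2 equiv, THF, −78 °C, high dilution) and intramolecular acylation of the alkenyllithium should then give 17 after collapse of the chelated tetrahedral intermediate on work-up.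

Step 22. Oxygen may abstract a ring hydrogen at C2 instead of a C14 hydrogen (wrong regiochemistry) or attack the other face of C1=C10 (poor facial selectivity). The fallback sets out from 28, returns at 29 and puts C1 under reagent control. Shi epoxidation of the only electron-rich olefin (fructose-derived ketone of the enantiomeric series matched to the required face, KHSO5, K2CO3 buffer, MeCN–H2O, 0 °C) gives (1S,3S,6R,10S)-3,13-bis(acetyloxy)-1,10-epoxygermacra-4Z,7(11)-dien-12,6-olide F5. Epoxide isomerisation (Me3SiOTf, 2,6-lutidine, toluene, −78 °C, then DBU), which breaks the C10–O bond and removes a C14 proton, gives (1S,3S,6R)-3,13-bis(acetyloxy)-1-[(trimethylsilyl)oxy]germacra-4Z,7(11),10(14)-trien-12,6-olide F6. Desilylation (citric acid, MeOH) gives (1S,3S,6R)-3,13-bis(acetyloxy)-1-hydroxygermacra-4Z,7(11),10(14)-trien-12,6-olide F7, and mesylation (MsCl, Et3N, CH2Cl2, −20 °C) gives (1S,3S,6R)-3,13-bis(acetyloxy)-1-[(methylsulfonyl)oxy]germacra-4Z,7(11),10(14)-trien-12,6-olide F8. Displacement with anhydrous H2O2 in ether should then give 29 with inversion at C1.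

Further compounds
F1 | step 21 | (3S,6R,7S)-3-(acetyloxy)-7-(phenylselanyl)germacra-1(10)E,4Z,11(13)-trien-12,6-olide | C/C1=C\C[C@H](OC(C)=O)/C(C)=C\[C@H]2OC(=O)C(=C)[C@@]2([Se]c3ccccc3)CC1
F2 | step 21 | (3S,6R)-3-(acetyloxy)-13-hydroxygermacra-1(10)E,4Z,7(11)-trien-12,6-olide | C/C1=C\C[C@H](OC(C)=O)/C(C)=C\[C@H]2OC(=O)C(CO)=C2CC1
F3 | step 11 | (3E)-6-{2-[(2Z)-3-iodobut-2-en-1-yl]-1,3-dithian-2-yl}-4-methylhex-3-enoic acid | C/C(I)=C/CC1(CC/C(C)=C/CC(=O)O)SCCCS1
F4 | step 11 | (3E)-6-{2-[(2Z)-3-iodobut-2-en-1-yl]-1,3-dithian-2-yl}-N-methoxy-N,4-dimethylhex-3-enamide | C/C(I)=C/CC1(CC/C(C)=C/CC(=O)N(C)OC)SCCCS1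
F5 | step 22 | (1S,3S,6R,10S)-3,13-bis(acetyloxy)-1,10-epoxygermacra-4Z,7(11)-dien-12,6-olide | C[C@]12CCC3=C(COC(C)=O)C(=O)O[C@@H]3/C=C(/C)[C@@H](OC(C)=O)C[C@@H]1O2
F6 | step 22 | (1S,3S,6R)-3,13-bis(acetyloxy)-1-[(trimethylsilyl)oxy]germacra-4Z,7(11),10(14)-trien-12,6-olide | C=C1CCC2=C(COC(C)=O)C(=O)O[C@@H]2/C=C(/C)[C@@H](OC(C)=O)C[C@@H]1O[Si](C)(C)C
F7 | step 22 | (1S,3S,6R)-3,13-bis(acetyloxy)-1-hydroxygermacra-4Z,7(11),10(14)-trien-12,6-olide | C=C1CCC2=C(COC(C)=O)C(=O)O[C@@H]2/C=C(/C)[C@@H](OC(C)=O)C[C@@H]1O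
F8 | step 22 | (1S,3S,6R)-3,13-bis(acetyloxy)-1-[(methylsulfonyl)oxy]germacra-4Z,7(11),10(14)-trien-12,6-olide | C=C1CCC2=C(COC(C)=O)C(=O)O[C@@H]2/C=C(/C)[C@@H](OC(C)=O)C[C@@H]1OS(C)(=O)=O
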